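## The problem

Compound 40 is two bicycles joined only by the C16–C17 ethylene. One is a cis-fused hydroazulene, cyclopentane C5–C9 sharing C5–C6 with the cycloheptene C2, C3, C4, C5, C6, C12, C15 (C1 is the methyl on C2, C13/C14 the methyls on C12, C10 the methyl on C9); the other is a cis-fused oxepan-3-one on a cyclohexane, C19, C21, C22, C23, C25, O28, C29 sharing C19–C29 with C18, C19, C29–C32 (C20 on C19, C33 on C32). The eight stereocentres form two clusters (C5, C6, C9, C15 and C18, C19, C29, C32) that cannot control each other across the linker, so each half must be made as one enantiomer and the union must set or respect C18. Within the halves, C15 relates to C6 only across the quaternary C12, whereas C29 can direct C19 through its oxygen, C19 the neighbouring C18, and the axial C20 methyl the face of C32. The two tertiary alcohols eliminate under acid; the C2=C3 alkene forbids late epoxidation or hydroboration elsewhere; C18 is epimerisable while C32 is a ketone; and the C23 ketone is best carried as a protected alcohol so that only one carbonyl meets the methyl nucleophile for C33. The enabling feature is that the cyclopentane with carbinol C9, the C4 arm on C5 and C12 on C6 is the linalool chain C4–C5–C9–C8–C7–C6–C12 closed between C5 and C6, so a C5 radical from a terminal C4–C5 epoxide can close 5-exo onto a C6=C12 prenyl alkene and leave C12 as an isopropenyl group. The catch is that 40 has the C10 methyl cis to both arms and the hydroxyl on the convex face, whereas in the radical transition state the C4 arm lies beside the smaller C9 substituent, which is oxygen. C9 is therefore used as a relay with oxygen cis to the arms and CH2SiMe3 standing in for C10, and is corrected later by Peterson elimination and convex-face hydration.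

## Retrosynthesis

**End game (40 ← 39 ← 38 ← 37).** No skeletal bond is cut for the C23 carbonyl: it comes last by oxidising the only secondary alcohol of triol 39. The C32–C33 bond is cut back to ketone 37. Keeping C32 as a ketone until after the union, rather than carrying a protected tertiary carbinol, provides the enolate needed for the union; the forward step asks only for equatorial methyl attack, which the axial C20 methyl should enforce.

**Union (37 ← 36 ← 35 ← 33 + 23).** C17–C18 and C19–C20 are cut together: methyl cuprate addition to enone 33 gives enolate 34, regiodefined at C18, which is captured by aldehyde 23. A C16–C17 olefination would need a selective reduction beside C2=C3 and would leave C18 to a protonation that enters from the wrong face. Alkylation with an unactivated halide next to a quaternary carbon is unreliable. The price is removal of the aldol hydroxyl (35 → 36 → 37). The precursors are two bicyclic fragments of similar size; the forward step must deliver methyl anti to O28 and the aldehyde anti to the oxepane.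

**Right half (33 ← 32 ← 31 ← 30 ← 29 ← 28 ← 27 ← 26 ← 25 ← 24).** The O28–C25 bond is cut to epoxy alcohol 31. An intramolecular epoxide opening at the tertiary carbon avoids an intermolecular tertiary etherification of a hindered secondary alcohol. It is placed before the quaternary centre exists, so that the later cuprate addition anti to O28 gives the cis fusion automatically. C19–C21 is cut to silyloxy enone 27 and Grignard reagent 2 (conjugate addition, then re-oxidation to 29). The single stereocentre C29 comes from transfer hydrogenation of commercial enone ketal 24.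

**Left aldehyde (23 ← 22 ← 21 ← 19).** C1–C2 is cut: the methyl-bearing alkene comes from ketone 19 through enol triflate 21. This places the double bond by kinetic enolisation toward the unhindered C3 rather than by elimination chemistry.

**C9 correction (19 ← 18 ← 17 ← 16).** The C9–O bond is cut to the exocyclic alkene 17, hydrated from the convex face of the finished bicycle. 17 comes from 16 by Peterson elimination, which can only form the alkene toward C10. This costs two steps but frees the radical cyclisation from having to place a methyl group in the most crowded position.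

**Seven-membered ring (16 ← 15 ← 13 + 14; 13 ← 9 + 10).** C12–C15 is cut: a hydrogen-atom-transfer radical at C12 adds to C15 of a 4-oxo-2-enoate, which is the only practical way to quaternise the isopropenyl carbon. C15=C16 (olefination with 14) and C3–C4 (alkylation with 10) are cut next, leaving cyclopentylmethanol 9.

**Key step (9 ← 8).** C5–C6 is cut: the cyclopentane and the C5/C6 stereocentres come from one tertiary carbinol in open-chain epoxide 8.

**Relay precursor (8 ← 7 ← 6 ← 5 ← 4 ← 2 + 3; 2 ← 1).** C9–C10 is cut to epoxy ketone 6 (chelation-controlled addition of Me3SiCH2MgCl). The epoxide carbon comes from Sharpless kinetic resolution of racemic dienol 4, itself from Grignard reagent 2 and acrolein 3. Reagent 2 is prepared once from bromide 1, and the same solution serves the right half.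

## Roads not taken

**Alternative 1:** The cut is C19–C29 and C18–C32 of the cyclohexane. A chiral oxazaborolidinium-catalysed Diels–Alder reaction of diene A1 with dienophile A2 would give cyclohexene A3.
- Merits: one catalytic step makes the quaternary C19 and fixes C18 and C29 with the relations 40 needs (formyl carbon cis to the silyloxy group by the endo rule, trans to the ester from the E-dienophile), with enantiocontrol from a catalyst rather than a resolution.
- Weak points: C32 arrives as a methylene and needs allylic oxidation before the carbinol can be built; the ester on C18 forces a C16–C17 union followed by a reduction selective against C2=C3; the oxepane is still to be made.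
- Comparison: for stereochemical economy in the right half A3 is better than the sequence 27 → 33 used here. The chosen plan sets against it a C32 ketone present from the start, which lets one operation (step 26) make C19–C20 and C17–C18 and join the halves. Alternative 1 also does not address the hydroazulene, where the real difficulty lies.

**Alternative 2:** The cut is C19–C21. Hydrogen-atom transfer (Fe(acac)3, PhSiH3) to the exocyclic methylene of vinyl ketone A4 would give a tertiary C19 radical that closes 7-endo onto the tethered enone, giving oxepanone A5.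
- Merits: the oxepanone appears at the correct oxidation level, the tether guarantees the cis fusion, and the C32 carbinol is already present.
- Weak points: A4 requires a tertiary ether between C25 and a hindered secondary allylic oxygen, for which there is no dependable intermolecular method; the 7-endo closure competes with simple reduction; the C17 arm is a neopentyl-type CH2O group that is a poor partner for the union.
- Comparison: in delivering the C23 ketone directly it is better than the protect-and-oxidise detour used here. The chosen plan sets against it a C25–O28 bond made intramolecularly from an epoxide on simple material, and a C19 centre whose formation also generates the enolate used for the fragment union.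

**Alternative 3:** The cut is C4–C5. The silyl ketene acetal of seven-membered lactone A6 would undergo Ireland–Claisen rearrangement to cycloheptene acid A7.
- Merits: the ring is formed with C2=C3 and its methyl already in place (no enol triflate, no regioselective enolisation), C5 is set by chirality transfer, and two vinyl groups remain as handles.
- Weak points: A6 needs C6, C15 and the carbinol carbon arranged around the quaternary C12 by acyclic stereocontrol; a seven-membered lactone must rearrange through a boat transition state; the cyclopentane and the C9 carbinol must still be annulated, and the two vinyl groups differentiated.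
- Comparison: in placing the alkene it is better than the route chosen. The chosen plan sets against it a cyclopentane whose two ring stereocentres come from one carbinol in a single cascade, and a seven-membered ring closed at the quaternary carbon by a radical reaction that tolerates congestion.

Key step: step 7

Assumption: C23 (made in step 22, oxidised in step 31) is drawn R and the aldol carbinol C17 of 35 and 36 (removed in step 28) is left undefined, since neither centre survives; the catalyst antipodes of steps 3, 17 and 22 are those predicted by the usual models and would be exchanged if the opposite sense were found.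

Step 1
Reactants: 1 5-bromo-2-methylpent-2-ene
Product: 2 (4-methylpent-3-en-1-yl)magnesium bromide (homoprenylmagnesium bromide), kept as a titrated THF solution under argon
Conditions: Mg turnings, THF, rt → 40 °C; titration
Reagents that add atoms: magnesium, [Mg]
Why: Grignard formation by insertion of magnesium into the primary C–Br bond; the open-chain homoallyl reagent is strongly favoured over its cyclopropylmethyl isomer and keeps in THF, so one batch is divided between steps 2 and 20.

Step 2
Reactants: 2 (4-methylpent-3-en-1-yl)magnesium bromide; 3 prop-2-enal (acrolein)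
Product: 4 rac-7-methylocta-1,6-dien-3-ol
Conditions: 3, THF, −78 °C; aq. NH4Cl
Reagents that add atoms: none
Why: Grignard 1,2-addition to the aldehyde carbonyl of acrolein, the normal course for organomagnesium reagents at low temperature; the alcohol is made racemic on purpose because step 3 resolves it.

Step 3
Reactants: 4 rac-7-methylocta-1,6-dien-3-ol
Product: 5 (1R)-5-methyl-1-[(2S)-oxiran-2-yl]hex-4-en-1-ol
Conditions: Ti(OiPr)4 (0.2 equiv), D-(−)-diisopropyl tartrate (0.25 equiv), t-BuOOH (0.45 equiv), 4 Å MS, CH2Cl2, −20 °C
Reagents that add atoms: tert-butyl hydroperoxide, CC(C)(C)OO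
Why: Sharpless kinetic resolution of a secondary allylic alcohol: with D-(−)-tartrate the (R)-alcohol should be epoxidised much faster than its antipode and on the face that gives the erythro (2S)-epoxide, so both centres of 5 come from the catalyst; at most half of 4 is converted and the isolated trisubstituted alkene is not touched by the titanium–tartrate system.

Step 4
Reactants: 5 (1R)-5-methyl-1-[(2S)-oxiran-2-yl]hex-4-en-1-ol
Product: 6 5-methyl-1-[(2S)-oxiran-2-yl]hex-4-en-1-one
Conditions: Dess–Martin periodinane, CH2Cl2, 0 °C → rt
Reagents that add atoms: none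
Why: Dess–Martin oxidation of the secondary alcohol under mild, non-basic conditions that leave the epoxide intact; the epoxide carbon keeps its S configuration.

Step 5
Reactants: 6 5-methyl-1-[(2S)-oxiran-2-yl]hex-4-en-1-one
Product: 7 (2R)-6-methyl-2-[(2S)-oxiran-2-yl]-1-(trimethylsilyl)hept-5-en-2-ol
Conditions: Me3SiCH2MgCl, Et2O/CH2Cl2, −78 °C; aq. NH4Cl
Reagents that add atoms: (trimethylsilyl)methylmagnesium chloride, C[Si](C)(C)C[Mg]Cl
Why: Chelation-controlled Grignard addition to an α,β-epoxy ketone: magnesium bridges the carbonyl and epoxide oxygens and the nucleophile enters from the hydrogen side of the epoxide carbon, which should fix C9 as R; the magnesium β-silyl alkoxide does not undergo Peterson elimination at this temperature.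

Step 6
Reactants: 7 (2R)-6-methyl-2-[(2S)-oxiran-2-yl]-1-(trimethylsilyl)hept-5-en-2-ol
Product: 8 triethylsilyl ether of 7
Conditions: Et3SiOTf, 2,6-lutidine, CH2Cl2, −78 °C
Reagents that add atoms: triethylsilyl trifluoromethanesulfonate, CC[Si](CC)(CC)OS(=O)(=O)C(F)(F)F
Why: Silyl triflate/2,6-lutidine silylation of a hindered tertiary alcohol at −78 °C, where a terminal epoxide survives; the ether prevents O–Ti chelation in step 7 and base-induced Peterson elimination in step 8.

Step 7
Reactants: 8 triethylsilyl ether of 7
Product: 9 {(1R,2R,5S)-5-(prop-1-en-2-yl)-2-[(triethylsilyl)oxy]-2-[(trimethylsilyl)methyl]cyclopentyl}methanol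
Conditions: Cp2TiCl2 (2.5 equiv), Mn dust, THF, rt (gives Cp2TiCl); slow addition of 8 (0.02 M); sat. aq. NaH2PO4
Reagents that add atoms: none
Why: Cp2TiCl (trivalent titanium) transfers one electron to the epoxide, which opens at the more substituted C5–O bond to give the secondary C5 radical and a C4 titanium alkoxide; the radical adds 5-exo-trig to C6 of the trisubstituted alkene and closes the cyclopentane, and the tertiary C12 radical is captured by a second Cp2TiCl and loses β-hydride from a methyl group to leave the isopropenyl unit. The closest known reaction type is the titanocene-mediated reductive epoxide opening with 5-exo cyclisation onto prenyl-type alkenes and dehydrogenative termination. C9 is not touched and controls both new centres: in the chair-like transition state of the 5-hexenyl radical the largest C9 substituent, CH2SiMe3, is pseudo-equatorial, so the silyloxy group is pseudo-axial on the face that receives C12. At the planar C5 radical the C4 arm all but eclipses that pseudo-axial substituent, which is tolerable for oxygen but not for a carbon group, so C4 should end cis to O9 (C5 configuration) and, being pseudo-equatorial, cis to C12 (C6 configuration, the usual 1,5-cis preference). The expected result is the all-cis O9/C4/C12 triad with C5 and C6 as in 40. The step needs ring closure to outrun capture of the C5 radical by a second titanium, which would end in β-elimination of the titanoxy group; slow addition at high dilution and the gem-disubstituent effect of the quaternary C9 should secure this. The silyl ether excludes O–Ti chelation, and the buffered work-up avoids acid-promoted Peterson elimination.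

Step 8
Reactants: 9 cyclopentylmethanol from step 7; 10 dimethyl (2-oxopropyl)phosphonate
Product: 13 dimethyl [2-oxo-4-(cyclopentyl)butyl]phosphonate (cyclopentyl = ring of 9 attached through C5), via primary triflate 11 (not isolated), via phosphonate dianion 12 (not isolated)
Conditions: 9, Tf2O, 2,6-lutidine, CH2Cl2, −78 °C; separately 10, NaH then n-BuLi, THF, 0 °C; combine, −78 → 0 °C; aq. NH4Cl
Reagents that add atoms: none
Why: The primary alcohol is activated as its triflate because C4 is β-branched and slow in SN2 reactions; the 1,3-dianion of the β-ketophosphonate alkylates at its terminal carbon, a standard way to extend such phosphonates, and puts C3, C2 and C15 in place.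

Step 9
Reactants: 13 β-ketophosphonate; 14 ethyl glyoxylate
Product: 15 ethyl (E)-4-oxo-6-(cyclopentyl)hex-2-enoate (cyclopentyl as in 9)
Conditions: LiCl, i-Pr2NEt, MeCN, 0 °C → rt
Reagents that add atoms: none
Why: Horner–Wadsworth–Emmons olefination under LiCl/amine conditions; the stabilised β-ketophosphonate anion gives the E-configured 4-oxo-2-enoate and the mild base leaves the silyl ether alone.

Step 10
Reactants: 15 ethyl (E)-4-oxo-6-(cyclopentyl)hex-2-enoate
Product: 16 ethyl 2-[4,4-dimethyl-6-oxo-1-(triethylsilyloxy)-1-(trimethylsilylmethyl)decahydroazulen-5-yl]acetate (cis-fused; H5, H6 and H15 on one face)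
Conditions: Fe(acac)3 (0.3 equiv), PhSiH3, EtOH/ethylene glycol, 60 °C
Reagents that add atoms: none
Why: Iron-hydride hydrogen-atom transfer to the 1,1-disubstituted alkene gives the tertiary C12 radical, which adds 7-exo-trig to C15 (the carbon β to the ester), and the resulting α-ester radical is reduced and protonated (reductive olefin coupling used intramolecularly). With H6 in the plane of the radical and the enoate carbon C16 pseudo-equatorial in a chair-like closure, C16 should end cis to C7 as in 40; C15 is α to the C2 ketone, so its ratio can be adjusted by base equilibration.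

Step 11
Reactants: 16 bicyclic keto ester
Product: 17 ethyl 2-(4,4-dimethyl-1-methylidene-6-oxodecahydroazulen-5-yl)acetate (cis-fused; H5, H6 and H15 on one face)
Conditions: 48% aq. HF, MeCN, 0 °C
Reagents that add atoms: none
Why: Acid-promoted Peterson elimination: loss of the silyloxy group gives a C9 cation stabilised by the β-silicon, which then loses the Me3Si group, so the alkene can only form toward C10; the relay stereocentre is erased and replaced by a prochiral exocyclic alkene.

Step 12
Reactants: 17 exocyclic alkene
Product: 18 ethyl 2-(1-hydroxy-1,4,4-trimethyl-6-oxodecahydroazulen-5-yl)acetate (C5, C6, C9 and C15 as in 40)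
Conditions: Co(acac)2 (0.2 equiv), PhSiH3, O2 (1 atm), i-PrOH, rt; aq. Na2S2O3
Reagents that add atoms: dioxygen, O=O
Why: Mukaiyama hydration: cobalt-hydride hydrogen-atom transfer to the terminal carbon C10 gives the tertiary C9 radical, which should be captured by O2 on the convex face of the cis-fused bicycle (the side of H5 and H6, away from C4 and the C12 methyls), so the hydroxyl ends trans to C4 and the new methyl cis to it, as in 40; the peroxide is reduced on work-up.

Step 13
Reactants: 18 hydroxy keto ester
Product: 19 triethylsilyl ether of 18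
Conditions: Et3SiOTf, 2,6-lutidine, CH2Cl2, −78 °C
Reagents that add atoms: triethylsilyl trifluoromethanesulfonate, CC[Si](CC)(CC)OS(=O)(=O)C(F)(F)F
Why: Silylation of the tertiary alcohol at low temperature, where the ketone is not converted into a silyl enol ether; the ether protects C9–OH from the bases and organometallics of steps 14–29.

Step 14
Reactants: 19 triethylsilyl ether of 18
Product: 21 C2 enol triflate of 19 (C2=C3), via potassium enolate 20 (not isolated)
Conditions: KN(SiMe3)2, THF, −78 °C; then PhNTf2
Reagents that add atoms: N-phenylbis(trifluoromethanesulfonimide), O=S(=O)(N(c1ccccc1)S(=O)(=O)C(F)(F)F)C(F)(F)F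
Why: Kinetic deprotonation removes a proton from the unhindered C3 methylene and not the tertiary C15–H next to the quaternary C12, and the potassium enolate is triflated on oxygen; this fixes the position of the future C2=C3 alkene.

Step 15
Reactants: 21 enol triflate
Product: 22 ethyl 2-[(1S,3aS,5R,8aS)-1,4,4,6-tetramethyl-1-(triethylsilyloxy)-1,2,3,3a,4,5,8,8a-octahydroazulen-5-yl]acetate
Conditions: MeMgBr, Fe(acac)3 (5 mol%), THF/NMP, −30 °C
Reagents that add atoms: methylmagnesium bromide, C[Mg]Br
Why: Iron-catalysed cross-coupling of an alkenyl triflate with a methyl Grignard reagent, which at −30 °C is faster than Grignard addition to the ethyl ester; it installs C1 without moving the double bond.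

Step 16
Reactants: 22 methylcycloheptene ester
Product: 23 2-[(1S,3aS,5R,8aS)-1,4,4,6-tetramethyl-1-(triethylsilyloxy)-1,2,3,3a,4,5,8,8a-octahydroazulen-5-yl]acetaldehyde
Conditions: i-Bu2AlH, CH2Cl2, −78 °C; aq. potassium sodium tartrate
Reagents that add atoms: none
Why: Partial reduction of the ester: at −78 °C the aluminium hemiacetal is stable and collapses to the aldehyde only on work-up.

Step 17
Reactants: 24 1,4-dioxaspiro[4.5]dec-6-en-8-one
Product: 25 (8R)-1,4-dioxaspiro[4.5]dec-6-en-8-ol
Conditions: RuCl[(R,R)-TsDPEN](p-cymene) (1 mol%), HCO2H/Et3N, CH2Cl2, rt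
Reagents that add atoms: none
Why: Noyori asymmetric transfer hydrogenation reduces the enone carbonyl 1,2; the alkene plays the part of the aryl group of an aryl ketone, so the (R,R)-catalyst should give the (R)-allylic alcohol.

Step 18
Reactants: 25 (8R)-1,4-dioxaspiro[4.5]dec-6-en-8-ol
Product: 26 tert-butyldimethylsilyl ether of 25
Conditions: t-BuMe2SiCl, imidazole, DMF, rt
Reagents that add atoms: tert-butyldimethylsilyl chloride, CC(C)(C)[Si](C)(C)Cl
Why: Standard silylation of a secondary allylic alcohol.

Step 19
Reactants: 26 silyl ether of 25
Product: 27 (4R)-4-[(tert-butyldimethylsilyl)oxy]cyclohex-2-en-1-one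
Conditions: PPTS (cat.), acetone/H2O, 50 °C
Reagents that add atoms: water, O
Why: Acid-catalysed ketal hydrolysis under pyridinium tosylate, mild enough to keep the allylic silyl ether; it unmasks the enone in which the carbinol carbon has become C4 (C29 of 40).

Step 20
Reactants: 27 (4R)-4-[(tert-butyldimethylsilyl)oxy]cyclohex-2-en-1-one; 2 (4-methylpent-3-en-1-yl)magnesium bromide (second portion of the solution from step 1)
Product: 28 trimethylsilyl enol ether of trans-4-(tert-butyldimethylsilyloxy)-3-(4-methylpent-3-en-1-yl)cyclohexanone
Conditions: 2, CuBr·SMe2 (10 mol%), Me3SiCl, THF, −78 °C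
Reagents that add atoms: chlorotrimethylsilane, C[Si](C)(C)Cl
Why: Copper-catalysed conjugate addition of the Grignard reagent with Me3SiCl as accelerator and enolate trap; addition occurs anti to the 4-silyloxy group, but the new C3 centre is removed in step 21 and only the regiodefined silyl enol ether matters.

Step 21
Reactants: 28 trimethylsilyl enol ether
Product: 29 (4R)-4-[(tert-butyldimethylsilyl)oxy]-3-(4-methylpent-3-en-1-yl)cyclohex-2-en-1-one
Conditions: Pd(OAc)2 (10 mol%), O2 (1 atm), DMSO, rt
Reagents that add atoms: none
Why: Saegusa–Ito oxidation: the palladium enolate formed from the silyl enol ether undergoes β-hydride elimination toward C3 and gives the 3-substituted enone with C29 untouched.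

Step 22
Reactants: 29 3-substituted silyloxy enone
Product: 30 (4R)-4-[(tert-butyldimethylsilyl)oxy]-3-{2-[(2R)-3,3-dimethyloxiran-2-yl]ethyl}cyclohex-2-en-1-one
Conditions: D-fructose-derived Shi ketone (0.3 equiv), KHSO5, K2CO3, MeCN/dimethoxymethane/aq. buffer (pH 10.5), 0 °C
Reagents that add atoms: potassium peroxymonosulfate, [K+].[O-]S(=O)(=O)OO
Why: Shi epoxidation: the chiral dioxirane epoxidises the electron-rich trisubstituted alkene and leaves the electron-poor enone alkene alone; reagent control gives one C23 epimer, which keeps all later intermediates single compounds.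

Step 23
Reactants: 30 epoxy silyl ether
Product: 31 (4R)-3-{2-[(2R)-3,3-dimethyloxiran-2-yl]ethyl}-4-hydroxycyclohex-2-en-1-one
Conditions: Bu4NF, AcOH, THF, 0 °C
Reagents that add atoms: none
Why: Fluoride desilylation buffered with acetic acid, so that the alkoxide neither opens the epoxide nor degrades the γ-hydroxy enone.

Step 24
Reactants: 31 epoxy alcohol
Product: 32 (3R,9aR)-3-hydroxy-2,2-dimethyl-3,4,5,8,9,9a-hexahydro-1-benzoxepin-7(2H)-one
Conditions: camphorsulfonic acid (10 mol%), CH2Cl2, 0 °C
Reagents that add atoms: none
Why: Brønsted-acid-catalysed intramolecular epoxide opening: O28 attacks the tertiary carbon C25, which carries most of the positive charge of the protonated trisubstituted epoxide (7-endo), forming the tertiary ether and the oxepane with C23 as a secondary alcohol; C29 is unchanged and C19 is still trigonal.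

Step 25
Reactants: 32 hydroxy oxepane enone
Product: 33 triethylsilyl ether of 32
Conditions: Et3SiCl, imidazole, DMF, 0 °C
Reagents that add atoms: chlorotriethylsilane, CC[Si](Cl)(CC)CC
Why: Silylation of the hindered secondary alcohol; it keeps C23 at the alcohol level so that only one ketone is present when the C33 methyl is added in step 29.

Step 26
Reactants: 33 triethylsilyl ether of 32; 23 left-half aldehyde
Product: 35 aldol adduct (β-hydroxy ketone with C17 carbinol epimers; C18, C19 and C29 as in 40), via lithium enolate 34 (not isolated)
Conditions: Me2CuLi (from MeLi and CuI), Et2O, −20 °C; then 23, −78 °C; AcOH then aq. NH4Cl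
Reagents that add atoms: lithium dimethylcuprate, [Li+].C[Cu-]C
Why: Conjugate addition of the cuprate methyl to C19 anti to the C29–O28 bond (axial attack opposite the allylic oxygen, as for 4-alkoxycyclohexenones) should make the quaternary centre and the cis ring fusion; the lithium enolate so formed, regiodefined at C18, adds to aldehyde 23 on the face anti to the oxepane ring (syn to the new C20 methyl), which sets C18. The C17 carbinol forms as a mixture and is removed in step 28.

Step 27
Reactants: 35 aldol adduct
Product: 36 O-(imidazol-1-ylthiocarbonyl) derivative of 35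
Conditions: 1,1'-thiocarbonyldiimidazole, toluene, 60 °C
Reagents that add atoms: 1,1'-thiocarbonyldiimidazole, S=C(n1ccnc1)n1ccnc1
Why: Thioacylation of the secondary aldol hydroxyl without added base, to limit retro-aldol and β-elimination; first half of a Barton–McCombie deoxygenation.

Step 28
Reactants: 36 thiocarbonyl derivative
Product: 37 C32 ketone with C9 and C23 triethylsilyl ethers (C18, C19 and C29 as in 40)
Conditions: Bu3SnH (0.2 M), AIBN (cat.), toluene, 90 °C
Reagents that add atoms: none
Why: Barton–McCombie deoxygenation: the stannyl radical adds to sulfur, the C17–O bond fragments and the secondary C17 radical takes hydrogen from Bu3SnH, kept concentrated so that reduction outruns 1,2-acyl migration of the β-keto radical; C18 is not enolised under these neutral conditions.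

Step 29
Reactants: 37 C32 ketone
Product: 38 C32 tertiary alcohol with C9 and C23 triethylsilyl ethers
Conditions: MeMgBr, CeCl3, THF, −78 °C
Reagents that add atoms: methylmagnesium bromide, C[Mg]Br
Why: Organocerium-assisted methyl addition to a hindered, enolisable ketone: with the C17 chain equatorial the C20 methyl is axial and blocks axial attack at C32, so the methyl should enter equatorially and the hydroxyl end axial, cis to C20 and to the C18 side chain, as in 40.

Step 30
Reactants: 38 bis(triethylsilyl) ether
Product: 39 triol (the C23 (R)-carbinol corresponding to 40)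
Conditions: Bu4NF, THF, rt → 40 °C
Reagents that add atoms: none
Why: Fluoride cleavage of both triethylsilyl ethers (secondary at C23, tertiary at C9) under non-acidic conditions that spare the two tertiary alcohols and the trisubstituted alkene.

Step 31
Reactants: 39 triol
Product: 40 target compound CNP0194989.5
Conditions: Dess–Martin periodinane, NaHCO3, CH2Cl2, rt
Reagents that add atoms: none
Why: Dess–Martin oxidation of the only secondary alcohol; tertiary alcohols and the alkene are inert, and the buffer avoids acid-promoted dehydration.

## Compound list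

1 | 5-bromo-2-methylpent-2-ene | CC(C)=CCCBr | starting material
2 | (4-methylpent-3-en-1-yl)magnesium bromide | CC(C)=CCC[Mg]Br | intermediate
3 | prop-2-enal (acrolein) | C=CC=O | starting material
4 | rac-7-methylocta-1,6-dien-3-ol | CC(C)=CCCC(O)C=C | intermediate
5 | (1R)-5-methyl-1-[(2S)-oxiran-2-yl]hex-4-en-1-ol | CC(C)=CCC[C@@H](O)[C@@H]1CO1 | intermediate
6 | 5-methyl-1-[(2S)-oxiran-2-yl]hex-4-en-1-one | CC(C)=CCCC(=O)[C@@H]1CO1 | intermediate
7 | (2R)-6-methyl-2-[(2S)-oxiran-2-yl]-1-(trimethylsilyl)hept-5-en-2-ol | CC(C)=CCC[C@@](C[Si](C)(C)C)(O)[C@@H]1CO1 | intermediate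
8 | triethylsilyl ether of 7 (key-step precursor) | CC(C)=CCC[C@@](C[Si](C)(C)C)(O[Si](CC)(CC)CC)[C@@H]1CO1 | intermediate
9 | {(1R,2R,5S)-5-(prop-1-en-2-yl)-2-[(triethylsilyl)oxy]-2-[(trimethylsilyl)methyl]cyclopentyl}methanol (O9, C4 and C12 all cis) | OC[C@H]1[C@H](CC[C@@]1(C[Si](C)(C)C)O[Si](CC)(CC)CC)C(C)=C | intermediate
10 | dimethyl (2-oxopropyl)phosphonate | COP(=O)(OC)CC(C)=O | starting material
11 | trifluoromethanesulfonate of 9 | FC(F)(F)S(=O)(=O)OC[C@H]1[C@H](CC[C@@]1(C[Si](C)(C)C)O[Si](CC)(CC)CC)C(C)=C | intermediate
12 | sodium lithium 1,3-dianion of 10 | [Na+].[Li+].[CH2-]C(=O)[CH-]P(=O)(OC)OC | intermediate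
13 | dimethyl [2-oxo-4-(cyclopentyl)butyl]phosphonate, ring of 9 | COP(=O)(OC)CC(=O)CC[C@H]1[C@H](CC[C@@]1(C[Si](C)(C)C)O[Si](CC)(CC)CC)C(C)=C | intermediate
14 | ethyl glyoxylate | CCOC(=O)C=O | starting material
15 | ethyl (E)-4-oxo-6-(cyclopentyl)hex-2-enoate, ring of 9 | CCOC(=O)/C=C/C(=O)CC[C@H]1[C@H](CC[C@@]1(C[Si](C)(C)C)O[Si](CC)(CC)CC)C(C)=C | intermediate
16 | ethyl 2-[4,4-dimethyl-6-oxo-1-(triethylsilyloxy)-1-(trimethylsilylmethyl)decahydroazulen-5-yl]acetate, cis-fused | O=C1CC[C@H]2[C@H](CC[C@@]2(C[Si](C)(C)C)O[Si](CC)(CC)CC)C(C)(C)[C@@H]1CC(=O)OCC | intermediate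
17 | ethyl 2-(4,4-dimethyl-1-methylidene-6-oxodecahydroazulen-5-yl)acetate, cis-fused | O=C1CC[C@H]2[C@H](CCC2=C)C(C)(C)[C@@H]1CC(=O)OCC | intermediate
18 | ethyl 2-(1-hydroxy-1,4,4-trimethyl-6-oxodecahydroazulen-5-yl)acetate, C5, C6, C9, C15 as in 40 | O=C1CC[C@H]2[C@H](CC[C@]2(C)O)C(C)(C)[C@@H]1CC(=O)OCC | intermediate
19 | triethylsilyl ether of 18 | O=C1CC[C@H]2[C@H](CC[C@]2(C)O[Si](CC)(CC)CC)C(C)(C)[C@@H]1CC(=O)OCC | intermediate
20 | potassium C2–C3 enolate of 19 | [K+].[O-]C1=CC[C@H]2[C@H](CC[C@]2(C)O[Si](CC)(CC)CC)C(C)(C)[C@@H]1CC(=O)OCC | intermediate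
21 | C2 enol triflate of 19 | FC(F)(F)S(=O)(=O)OC1=CC[C@H]2[C@H](CC[C@]2(C)O[Si](CC)(CC)CC)C(C)(C)[C@@H]1CC(=O)OCC | intermediate
22 | ethyl 2-[(1S,3aS,5R,8aS)-1,4,4,6-tetramethyl-1-(triethylsilyloxy)-1,2,3,3a,4,5,8,8a-octahydroazulen-5-yl]acetate | CC1=CC[C@H]2[C@H](CC[C@]2(C)O[Si](CC)(CC)CC)C(C)(C)[C@@H]1CC(=O)OCC | intermediate
23 | 2-[(1S,3aS,5R,8aS)-1,4,4,6-tetramethyl-1-(triethylsilyloxy)-1,2,3,3a,4,5,8,8a-octahydroazulen-5-yl]acetaldehyde | CC1=CC[C@H]2[C@H](CC[C@]2(C)O[Si](CC)(CC)CC)C(C)(C)[C@@H]1CC=O | intermediate
24 | 1,4-dioxaspiro[4.5]dec-6-en-8-one | O=C1C=CC2(CC1)OCCO2 | starting material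
25 | (8R)-1,4-dioxaspiro[4.5]dec-6-en-8-ol | O[C@H]1C=CC2(CC1)OCCO2 | intermediate
26 | tert-butyldimethylsilyl ether of 25 | CC(C)(C)[Si](C)(C)O[C@H]1C=CC2(CC1)OCCO2 | intermediate
27 | (4R)-4-[(tert-butyldimethylsilyl)oxy]cyclohex-2-en-1-one | O=C1C=C[C@H](O[Si](C)(C)C(C)(C)C)CC1 | intermediate
28 | trimethylsilyl enol ether of trans-4-(tert-butyldimethylsilyloxy)-3-(4-methylpent-3-en-1-yl)cyclohexanone | C[Si](C)(C)OC1=C[C@@H](CCC=C(C)C)[C@H](O[Si](C)(C)C(C)(C)C)CC1 | intermediate
29 | (4R)-4-[(tert-butyldimethylsilyl)oxy]-3-(4-methylpent-3-en-1-yl)cyclohex-2-en-1-one | O=C1C=C(CCC=C(C)C)[C@H](O[Si](C)(C)C(C)(C)C)CC1 | intermediate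
30 | (4R)-4-[(tert-butyldimethylsilyl)oxy]-3-{2-[(2R)-3,3-dimethyloxiran-2-yl]ethyl}cyclohex-2-en-1-one | O=C1C=C(CC[C@H]2OC2(C)C)[C@H](O[Si](C)(C)C(C)(C)C)CC1 | intermediate
31 | (4R)-3-{2-[(2R)-3,3-dimethyloxiran-2-yl]ethyl}-4-hydroxycyclohex-2-en-1-one | O=C1C=C(CC[C@H]2OC2(C)C)[C@H](O)CC1 | intermediate
32 | (3R,9aR)-3-hydroxy-2,2-dimethyl-3,4,5,8,9,9a-hexahydro-1-benzoxepin-7(2H)-one | O=C1C=C2CC[C@@H](O)C(C)(C)O[C@@H]2CC1 | intermediate
33 | triethylsilyl ether of 32 | O=C1C=C2CC[C@@H](O[Si](CC)(CC)CC)C(C)(C)O[C@@H]2CC1 | intermediate
34 | lithium C32–C18 enolate of the conjugate adduct of 33 (C20 methyl anti to O28) | [Li+].[O-]C1=C[C@]2(C)CC[C@@H](O[Si](CC)(CC)CC)C(C)(C)O[C@@H]2CC1 | intermediate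
35 | aldol adduct (C17 carbinol epimers) | CC1=CC[C@H]2[C@H](CC[C@]2(C)O[Si](CC)(CC)CC)C(C)(C)[C@@H]1CC(O)[C@H]1[C@]2(C)CC[C@@H](O[Si](CC)(CC)CC)C(C)(C)O[C@@H]2CCC1=O | intermediate
36 | O-(imidazol-1-ylthiocarbonyl) derivative of 35 | CC1=CC[C@H]2[C@H](CC[C@]2(C)O[Si](CC)(CC)CC)C(C)(C)[C@@H]1CC(OC(=S)n1ccnc1)[C@H]1[C@]2(C)CC[C@@H](O[Si](CC)(CC)CC)C(C)(C)O[C@@H]2CCC1=O | intermediate
37 | C32 ketone, 9,23-bis(triethylsilyl) ether | CC1=CC[C@H]2[C@H](CC[C@]2(C)O[Si](CC)(CC)CC)C(C)(C)[C@@H]1CC[C@H]1[C@]2(C)CC[C@@H](O[Si](CC)(CC)CC)C(C)(C)O[C@@H]2CCC1=O | intermediate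
38 | C32 tertiary alcohol, 9,23-bis(triethylsilyl) ether | CC1=CC[C@H]2[C@H](CC[C@]2(C)O[Si](CC)(CC)CC)C(C)(C)[C@@H]1CC[C@H]1[C@]2(C)CC[C@@H](O[Si](CC)(CC)CC)C(C)(C)O[C@@H]2CC[C@@]1(C)O | intermediate
39 | triol, (23R)-23-hydroxy analogue of 40 | CC1=CC[C@H]2[C@H](CC[C@]2(C)O)C(C)(C)[C@@H]1CC[C@H]1[C@]2(C)CC[C@@H](O)C(C)(C)O[C@@H]2CC[C@@]1(C)O | intermediate
40 | CNP0194989.5 | CC1=CC[C@H]2[C@H](CC[C@]2(C)O)C(C)(C)[C@@H]1CC[C@H]1[C@]2(C)CCC(=O)C(C)(C)O[C@@H]2CC[C@@]1(C)O | target

## Step count and least certain steps

Total: 31 steps. Longest linear sequence: 22 steps (steps 1–16, then 26–31); the right half (steps 17–25) is a nine-step branch that takes its side chain from the Grignard solution of step 1.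

**Step 7 (key step).** What may go wrong: capture of the C5 radical by a second titanium before ring closure, followed by β-elimination of the titanoxy group, or slow electron transfer to an epoxide crowded by the fully substituted C9; either returns open-chain material. Fallback, from racemic 4 back to 9: the relay is moved to a secondary carbinol and the quaternary C9 is built afterwards. Kinetic resolution of 4 with L-(+)-diisopropyl tartrate gives the enantiomeric epoxy alcohol (1S)-5-methyl-1-[(2R)-oxiran-2-yl]hex-4-en-1-ol F1, which is silylated (t-BuMe2SiCl, imidazole) to its tert-butyldimethylsilyl ether F2. Cp2TiCl cyclisation of F2, in which the C4 arm eclipses the C9 hydrogen and lies anti to the silyloxy group, should give the cyclopentylmethanol F3 (O9 trans to both arms, C5 and C6 as in 9). Protection as the 4-methoxybenzyl ether F4 (NaH, 4-methoxybenzyl chloride), desilylation (Bu4NF) to the cyclopentanol F5 and Dess–Martin oxidation give the cyclopentanone F6. Me3SiCH2MgCl/CeCl3 should add anti to the neighbouring C4 arm to give the tertiary β-hydroxysilane F7 with the C9 configuration of 9; it is silylated (Et3SiOTf) to the triethylsilyl ether F8 and freed from the 4-methoxybenzyl group with DDQ, rejoining the route at 9.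

**Step 10.** What may go wrong: the 7-exo closure is slow enough for the C12 radical to be reduced first, or the ring closes without facial control at C15. Fallback, from 9 back to 17: the ring is closed by an ionic C2–C3 bond formation. Triflate 11 is alkylated with the lithium enolate of tert-butyl acetate to give the tert-butyl ester F9. Intermolecular iron-hydride coupling of its isopropenyl group with diethyl fumarate, a symmetrical acceptor, gives the triester F10. Dieckmann condensation (KOt-Bu) of the C3 ester enolate onto the C15-bound ethyl ester gives the bicyclic β-keto ester F11. CF3CO2H then cleaves the tert-butyl ester, the β-keto acid decarboxylates on warming and the silyl ether undergoes the Peterson elimination in the same medium, rejoining the route at 17 after base equilibration of C15.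

**Step 12.** What may go wrong: capture of the C9 radical from the concave face, or migration of the exocyclic alkene into the ring under the hydride conditions. Fallback, from 17 back to 18: oxygen is delivered by a bulky electrophile and the methyl group is made by reduction. Dimethyldioxirane epoxidation from the convex face gives the spiro-epoxide F12, sodium phenylselenide opens it at the CH2 terminus to the β-hydroxy selenide F13, and Bu3SnH/AIBN removes selenium to give 18.

**Step 24.** What may go wrong: attack of O28 at C23 instead of C25 (6-exo opening to a tetrahydropyran). Fallback, from 29 back to 32: the C25–O28 bond is made by Markovnikov oxymercuration. Desilylation of 29 (Bu4NF) gives the hydroxy enone F14, and Hg(OCOCF3)2 closes the oxepane at the tertiary carbon to the organomercurial F15. Bu3SnH under air followed by PPh3 replaces mercury by hydroxyl and gives 32 together with its C23 epimer F16, which is carried on with it because C23 ends as the ketone.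

**Step 26.** What may go wrong: proton transfer from the enolisable aldehyde 23 to enolate 34, retro-aldol on work-up, β-elimination during the thioacylation of step 27, or attack on the hindered face at C18. Fallback, from 33 and 23 back to 37: alkylation replaces the aldol. Conjugate addition of Me2CuLi to 33 in the presence of Me3SiCl gives the trimethylsilyl enol ether F17. Aldehyde 23 is reduced (NaBH4) to the primary alcohol F18 and converted (Tf2O, 2,6-lutidine) into the triflate F19. MeLi regenerates enolate 34 from F17, and its alkylation with F19 gives 37 directly, without steps 27 and 28.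

## Further compounds

F1 | step 7 | (1S)-5-methyl-1-[(2R)-oxiran-2-yl]hex-4-en-1-ol | CC(C)=CCC[C@H](O)[C@H]1CO1
F2 | step 7 | tert-butyldimethylsilyl ether of F1 | CC(C)=CCC[C@H](O[Si](C)(C)C(C)(C)C)[C@H]1CO1
F3 | step 7 | [2-(tert-butyldimethylsilyloxy)-5-(prop-1-en-2-yl)cyclopentyl]methanol, O9 trans to C4 and C12 | OC[C@H]1[C@H](CC[C@@H]1O[Si](C)(C)C(C)(C)C)C(C)=C
F4 | step 7 | 4-methoxybenzyl ether of F3 | COc1ccc(COC[C@H]2[C@H](CC[C@@H]2O[Si](C)(C)C(C)(C)C)C(C)=C)cc1
F5 | step 7 | 2-[(4-methoxybenzyloxy)methyl]-3-(prop-1-en-2-yl)cyclopentanol | COc1ccc(COC[C@H]2[C@H](CC[C@@H]2O)C(C)=C)cc1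
F6 | step 7 | cis-2-[(4-methoxybenzyloxy)methyl]-3-(prop-1-en-2-yl)cyclopentanone | COc1ccc(COC[C@H]2[C@H](CCC2=O)C(C)=C)cc1
F7 | step 7 | 2-[(4-methoxybenzyloxy)methyl]-3-(prop-1-en-2-yl)-1-[(trimethylsilyl)methyl]cyclopentanol, O9 cis to both arms | COc1ccc(COC[C@H]2[C@H](CC[C@@]2(C[Si](C)(C)C)O)C(C)=C)cc1
F8 | step 7 | triethylsilyl ether of F7 | COc1ccc(COC[C@H]2[C@H](CC[C@@]2(C[Si](C)(C)C)O[Si](CC)(CC)CC)C(C)=C)cc1
F9 | step 10 | tert-butyl 3-(cyclopentyl)propanoate, ring of 9 | CC(C)(C)OC(=O)CC[C@H]1[C@H](CC[C@@]1(C[Si](C)(C)C)O[Si](CC)(CC)CC)C(C)=C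
F10 | step 10 | diethyl 2-[2-(cyclopentyl)propan-2-yl]succinate bearing the tert-butyl propanoate arm (C15 epimers) | CC(C)(C)OC(=O)CC[C@H]1[C@H](CC[C@@]1(C[Si](C)(C)C)O[Si](CC)(CC)CC)C(C)(C)C(CC(=O)OCC)C(=O)OCC
F11 | step 10 | bicyclic β-keto ester, tert-butyl ester on C3 (C3 and C15 epimers) | O=C1C(C(=O)OC(C)(C)C)C[C@H]2[C@H](CC[C@@]2(C[Si](C)(C)C)O[Si](CC)(CC)CC)C(C)(C)C1CC(=O)OCC
F12 | step 12 | C9 spiro-epoxide of 17, oxygen on the convex face | O=C1CC[C@H]2[C@H](CC[C@@]23CO3)C(C)(C)[C@@H]1CC(=O)OCC
F13 | step 12 | C10 phenylselanyl derivative of 18 | O=C1CC[C@H]2[C@H](CC[C@]2(C[Se]c2ccccc2)O)C(C)(C)[C@@H]1CC(=O)OCC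
F14 | step 24 | (4R)-4-hydroxy-3-(4-methylpent-3-en-1-yl)cyclohex-2-en-1-one | O=C1C=C(CCC=C(C)C)[C@H](O)CC1
F15 | step 24 | C23 trifluoroacetoxymercurio oxepane enone (C23 epimers) | O=C1C=C2CCC([Hg]OC(=O)C(F)(F)F)C(C)(C)O[C@@H]2CC1
F16 | step 24 | (3S,9aR)-3-hydroxy-2,2-dimethyl-3,4,5,8,9,9a-hexahydro-1-benzoxepin-7(2H)-one | O=C1C=C2CC[C@H](O)C(C)(C)O[C@@H]2CC1
F17 | step 26 | trimethylsilyl enol ether corresponding to enolate 34 | C[Si](C)(C)OC1=C[C@]2(C)CC[C@@H](O[Si](CC)(CC)CC)C(C)(C)O[C@@H]2CC1
F18 | step 26 | 2-(octahydroazulen-5-yl)ethanol from reduction of 23 | CC1=CC[C@H]2[C@H](CC[C@]2(C)O[Si](CC)(CC)CC)C(C)(C)[C@@H]1CCO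
F19 | step 26 | trifluoromethanesulfonate of F18 | CC1=CC[C@H]2[C@H](CC[C@]2(C)O[Si](CC)(CC)CC)C(C)(C)[C@@H]1CCOS(=O)(=O)C(F)(F)F
A1 | alternative 1 | (E)-1-(tert-butyldimethylsilyloxy)buta-1,3-diene | C=C/C=C/O[Si](C)(C)C(C)(C)C
A2 | alternative 1 | ethyl (E)-3-methyl-4-oxobut-2-enoate | CCOC(=O)/C=C(\C)C=O
A3 | alternative 1 | ethyl 2-formyl-2-methyl-3-(tert-butyldimethylsilyloxy)cyclohex-4-ene-1-carboxylate | O=C[C@@]1(C)[C@H](C(=O)OCC)CC=C[C@H]1O[Si](C)(C)C(C)(C)C
A4 | alternative 2 | O28-tethered vinyl ketone with exocyclic C19 methylene | COCOC[C@H]1C(=C)[C@H](OC(C)(C)C(=O)C=C)C=C[C@@]1(C)O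
A5 | alternative 2 | cis-fused oxepanone–cyclohexene with the C17 arm | COCOC[C@H]1[C@]2(C)CCC(=O)C(C)(C)O[C@@H]2C=C[C@@]1(C)O
A6 | alternative 3 | 4,6,7-triethenyl-5,5,7-trimethyloxepan-2-one (C7 configuration left open, to fit the boat transition state) | O=C1C[C@H](C=C)C(C)(C)[C@H](C=C)C(C)(C=C)O1
A7 | alternative 3 | 4,6,6-trimethyl-5,7-divinylcyclohept-3-ene-1-carboxylic acid | CC1=CC[C@H](C(=O)O)[C@H](C=C)C(C)(C)[C@@H]1C=C
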